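**Plan**
1. Retrosynthesis: the two isovalerate C–O bonds and the formyl mask are cut first. The oxirane is then cut at C3, removing the CH2 with both of its ring bonds (C2–C3 and O–C3) to leave an aryl silyloxymethyl ketone. Last, the aryl–C(=O) bond is cut to an arylmagnesium reagent and a glycolic Weinreb amide.
2. Enabling feature: the oxirane is terminal. Ring carbon C3 is a bare CH2 bonded only to the ring oxygen and to quaternary C2, which carries the benzene ring and the CH2O arm. C3 therefore corresponds to a methylene ylide carbon and C2 to a ketone carbonyl carbon.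
3. Forward: amide 3 (two steps from methyl glycolate) and aryl bromide 6 (two steps from 4-bromo-3-hydroxybenzaldehyde) are joined to ketone 9. The oxirane, the only ring made, is closed in step 6; both silyl ethers are then exchanged for isovalerates and the dimethyl acetal is hydrolysed last.
4. Stereochemistry: the single stereocentre (C2, R) is created in step 6 under control of a chiral lanthanum–lithium binaphthoxide complex. Afterwards no bond to C2 is broken and no free alkoxide is allowed to persist next to the oxirane.

Key step: step 6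

Remark: which antipode of the binaphthoxide complex gives the (R)-oxirane from an aryl silyloxymethyl ketone is taken by analogy with aryl methyl ketones. The complex from (R)-BINOL is written, and the complex from (S)-BINOL would be used instead if a first sample of 13 proved to be the antipode.

**Step 1**
Reactants: 1 methyl glycolate
Product: 2 methyl 2-(tert-butyldimethylsilyloxy)acetate
Conditions: TBSCl, imidazole, CH2Cl2, 0 °C → rt
Reagents that add atoms: tert-butyldimethylsilyl chloride, CC(C)(C)[Si](C)(C)Cl
Why: Imidazole-mediated silyl ether formation at the unhindered primary hydroxyl should be clean and leaves the methyl ester untouched.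

**Step 2**
Reactants: 2 methyl 2-(tert-butyldimethylsilyloxy)acetate
Product: 3 2-(tert-butyldimethylsilyloxy)-N-methoxy-N-methylacetamide
Conditions: MeNH(OMe)·HCl, i-PrMgCl, THF, −20 → 0 °C
Reagents that add atoms: N,O-dimethylhydroxylamine hydrochloride, CNOC.Cl
Why: The chloromagnesium amide generated from the hydroxylamine salt should displace methoxide from the ester (direct ester-to-Weinreb-amide aminolysis), with the silyl ether inert to the base at this temperature.

**Step 3**
Reactants: 4 4-bromo-3-hydroxybenzaldehyde
Product: 5 4-bromo-3-(triisopropylsilyloxy)benzaldehyde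
Conditions: TIPSCl, imidazole, DMF, rt
Reagents that add atoms: triisopropylsilyl chloride, CC(C)[Si](Cl)(C(C)C)C(C)C
Why: Silyl ether formation at the acidic phenol should be fast, and the bulky triisopropylsilyl group is chosen because it withstands the organomagnesium and ylide steps and resists O→C silyl migration to an ortho-metalated carbon.

**Step 4**
Reactants: 5 4-bromo-3-(triisopropylsilyloxy)benzaldehyde
Product: 6 1-bromo-4-(dimethoxymethyl)-2-(triisopropylsilyloxy)benzene
Conditions: HC(OMe)3, MeOH, p-TsOH·H2O (cat.), rt; Et3N quench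
Reagents that add atoms: trimethyl orthoformate, COC(OC)OC; methanol, CO
Why: Acid-catalysed acetalisation with the orthoformate as water scavenger should give the dimethyl acetal, which is inert to organomagnesium and ylide reagents yet hydrolyses under much milder acid than a cyclic acetal, while the aryl silyl ether tolerates brief catalytic acid in methanol.

**Step 5**
Reactants: 6 1-bromo-4-(dimethoxymethyl)-2-(triisopropylsilyloxy)benzene; 3 2-(tert-butyldimethylsilyloxy)-N-methoxy-N-methylacetamide
Product: 9 2-(tert-butyldimethylsilyloxy)-1-[4-(dimethoxymethyl)-2-(triisopropylsilyloxy)phenyl]ethan-1-one, via arylmagnesium bromide 7 (not isolated), via chelated tetrahedral adduct 8 (not isolated)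
Conditions: Mg turnings, LiCl, i-Bu2AlH (1 mol%), THF, rt; then 3, −20 °C → rt; pH 7 phosphate buffer / aq. NH4Cl, 0 °C
Reagents that add atoms: none
Why: Magnesium insertion into the aryl C–Br bond followed by acylation with the amide (Weinreb ketone synthesis) should stop at the ketone because the N-methoxy chelate 8 persists until the near-neutral quench, and an aryl magnesium rather than an aryl lithium species avoids silyl migration from the ortho-silyloxy group.

**Step 6**
Reactants: 9 2-(tert-butyldimethylsilyloxy)-1-[4-(dimethoxymethyl)-2-(triisopropylsilyloxy)phenyl]ethan-1-one; 10 trimethylsulfoxonium chloride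
Product: 13 (R)-2-[(tert-butyldimethylsilyloxy)methyl]-2-[4-(dimethoxymethyl)-2-(triisopropylsilyloxy)phenyl]oxirane, via dimethyloxosulfonium methylide 11 (not isolated), via sulfoxonium betaine 12 (not isolated)
Conditions: 10, NaH, THF, reflux, filtered under Ar (ylide solution, 1.2 equiv); added to 9, LaLi3[(R)-1,1'-bi-2-naphthoxide]3 (5–10 mol%), tris(2,4,6-trimethoxyphenyl)phosphine oxide (5–10 mol%), 5 Å molecular sieves, THF, rt
Reagents that add atoms: none
Why: The ylide carbon of 11 adds to the lanthanum-activated carbonyl carbon of 9 to give betaine 12 (new C2–C3 bond), and the alkoxide oxygen then displaces dimethyl sulfoxide from the CH2 (new O–C3 bond). The closest known reaction type is the catalytic asymmetric Corey–Chaykovsky epoxidation of ketones with dimethyloxosulfonium methylide under a lanthanum–lithium binaphthoxide complex and a triarylphosphine oxide. The oxirane closes in the 3-exo-tet mode, and because the displacement takes place at the CH2 the configuration fixed at C2 in the addition is carried into the ring unchanged. The stereocentre is set by the chiral heterobimetallic complex (reagent control), which binds the ketone on trivalent lanthanum and the ylide on a lithium binaphthoxide arm so that the methylene reaches one carbonyl face. The step needs carbonyl-face selectivity, which the substrate supports through the size gap between the ortho-silyloxyaryl flank and the CH2OSi flank and through silyl ether oxygens too weakly donating to chelate lanthanum. It also needs chemoselectivity, which is secured by the dimethyl acetal mask on the formyl carbon and by limiting the ylide to a small excess at room temperature so that the oxirane is not expanded to an oxetane.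

**Step 7**
Reactants: 13 (R)-2-[(tert-butyldimethylsilyloxy)methyl]-2-[4-(dimethoxymethyl)-2-(triisopropylsilyloxy)phenyl]oxirane; 14 isovaleric anhydride
Product: 16 [(R)-2-[4-(dimethoxymethyl)-2-(3-methylbutanoyloxy)phenyl]oxiran-2-yl]methyl 3-methylbutanoate, via aryl isovalerate silyl ether 15 (not isolated)
Conditions: 14 (6 equiv), DMAP (0.2 equiv), TBAF (1 M in THF, 2.5 equiv, slow addition), THF, 0 °C → rt
Reagents that add atoms: none
Why: Fluoride attacks silicon first at the aryl silyl ether and then at the primary silyl ether, and each oxyanion is acylated at once by the excess anhydride (one-pot fluoride-mediated silyl ether to ester exchange with DMAP catalysis), so no alkoxide or phenoxide lingers beside the oxirane to cause a Payne rearrangement or ring opening and no bond at C2 is touched.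

**Step 8**
Reactants: 16 [(R)-2-[4-(dimethoxymethyl)-2-(3-methylbutanoyloxy)phenyl]oxiran-2-yl]methyl 3-methylbutanoate
Product: 17 [(2R)-2-[4-formyl-2-(3-methylbutanoyloxy)phenyl]oxiran-2-yl]methyl 3-methylbutanoate (CNP0274578.1)
Conditions: PPTS (0.2 equiv), THF–H2O (5:1), 0 °C → rt; aq. NaHCO3
Reagents that add atoms: water, O
Why: Mild Brønsted acid hydrolysis of an acyclic aryl dimethyl acetal (acetal deprotection) should outpace protonolysis of the oxirane, whose benzylic cation is disfavoured by the acyloxymethyl group and the electron-poor aryl ring, and both esters are stable at this acidity.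

**Compound list**
1 | methyl glycolate | COC(=O)CO | starting material
2 | methyl 2-(tert-butyldimethylsilyloxy)acetate | COC(=O)CO[Si](C)(C)C(C)(C)C | intermediate
3 | 2-(tert-butyldimethylsilyloxy)-N-methoxy-N-methylacetamide | CON(C)C(=O)CO[Si](C)(C)C(C)(C)C | intermediate
4 | 4-bromo-3-hydroxybenzaldehyde | O=Cc1ccc(Br)c(O)c1 | starting material
5 | 4-bromo-3-(triisopropylsilyloxy)benzaldehyde | O=Cc1ccc(Br)c(O[Si](C(C)C)(C(C)C)C(C)C)c1 | intermediate
6 | 1-bromo-4-(dimethoxymethyl)-2-(triisopropylsilyloxy)benzene | COC(OC)c1ccc(Br)c(O[Si](C(C)C)(C(C)C)C(C)C)c1 | intermediate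
7 | [4-(dimethoxymethyl)-2-(triisopropylsilyloxy)phenyl]magnesium bromide (LiCl-solvated; not isolated) | COC(OC)c1ccc([Mg]Br)c(O[Si](C(C)C)(C(C)C)C(C)C)c1 | intermediate
8 | bromomagnesium alkoxide of the tetrahedral N-methoxy-N-methyl hemiaminal from 7 and 3 (racemic at the carbinol carbon; not isolated) | CON(C)C(CO[Si](C)(C)C(C)(C)C)(O[Mg]Br)c1ccc(C(OC)OC)cc1O[Si](C(C)C)(C(C)C)C(C)C | intermediate
9 | 2-(tert-butyldimethylsilyloxy)-1-[4-(dimethoxymethyl)-2-(triisopropylsilyloxy)phenyl]ethan-1-one | CC(C)(C)[Si](C)(C)OCC(=O)c1ccc(C(OC)OC)cc1O[Si](C(C)C)(C(C)C)C(C)C | intermediate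
10 | trimethylsulfoxonium chloride | C[S+](C)(C)=O.[Cl-] | starting material
11 | dimethyloxosulfonium methylide (THF solution; not isolated) | C[S+](C)(=O)[CH2-] | intermediate
12 | (S)-2-[4-(dimethoxymethyl)-2-(triisopropylsilyloxy)phenyl]-1-(tert-butyldimethylsilyloxy)-3-(dimethyloxosulfonio)propan-2-olate, metal-bound betaine (not isolated) | CC(C)(C)[Si](C)(C)OC[C@@]([O-])(c1ccc(C(OC)OC)cc1O[Si](C(C)C)(C(C)C)C(C)C)C[S+](C)(C)=O | intermediate
13 | (R)-2-[(tert-butyldimethylsilyloxy)methyl]-2-[4-(dimethoxymethyl)-2-(triisopropylsilyloxy)phenyl]oxirane | CC(C)(C)[Si](C)(C)OC[C@@]1(c2ccc(C(OC)OC)cc2O[Si](C(C)C)(C(C)C)C(C)C)CO1 | intermediate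
14 | isovaleric anhydride (3-methylbutanoic anhydride) | CC(C)CC(=O)OC(=O)CC(C)C | starting material
15 | 2-[(R)-2-[(tert-butyldimethylsilyloxy)methyl]oxiran-2-yl]-5-(dimethoxymethyl)phenyl 3-methylbutanoate (not isolated) | CC(C)(C)[Si](C)(C)OC[C@@]1(c2ccc(C(OC)OC)cc2OC(=O)CC(C)C)CO1 | intermediate
16 | [(R)-2-[4-(dimethoxymethyl)-2-(3-methylbutanoyloxy)phenyl]oxiran-2-yl]methyl 3-methylbutanoate | CC(C)CC(=O)OC[C@@]1(c2ccc(C(OC)OC)cc2OC(=O)CC(C)C)CO1 | intermediate
17 | [(2R)-2-[4-formyl-2-(3-methylbutanoyloxy)phenyl]oxiran-2-yl]methyl 3-methylbutanoate | CC(C)CC(=O)OC[C@@]1(c2ccc(C=O)cc2OC(=O)CC(C)C)CO1 | target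

**Totals**
Total step count: 8.
Longest linear sequence: 6 steps (4 → 5 → 6 → 9 → 13 → 16 → 17); the amide branch 1 → 2 → 3 adds 2 steps.

**Steps most likely to fail**

Step 6. The risk is poor carbonyl-face discrimination, because the CH2OSi flank is larger than the methyl group for which this catalyst is best documented. Addition to the ortho-substituted ketone may also be slow, and a second ylide may expand the oxirane to an oxetane. The fallback sets out from 9 and returns at 16, and makes the oxirane by oxygen transfer to an alkene instead. Wittig methylenation of 9 (Ph3PCH3Br, KN(SiMe3)2, THF, 0 °C → rt) should give tert-butyl({2-[4-(dimethoxymethyl)-2-(triisopropylsilyloxy)phenyl]prop-2-en-1-yl}oxy)dimethylsilane F1. PPTS in dry methanol should then remove only the primary silyl group, the aryl silyl ether and the dimethyl acetal being stable in that medium, to give 2-[4-(dimethoxymethyl)-2-(triisopropylsilyloxy)phenyl]prop-2-en-1-ol F2. Sharpless asymmetric epoxidation (Ti(O-i-Pr)4, L-(+)-diethyl tartrate, t-BuOOH, 4 Å molecular sieves, CH2Cl2, −20 °C) should give [(S)-2-[4-(dimethoxymethyl)-2-(triisopropylsilyloxy)phenyl]oxiran-2-yl]methanol F3. F3 has the same spatial arrangement as 13; the descriptor changes only because CH2OH ranks below the ring CH2. Exposing F3 to the conditions of step 7 acylates the free hydroxyl and exchanges the aryl silyl ether, giving 16.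

Step 7. The risk is incomplete cleavage of the primary silyl ether, or an oxyanion that lives long enough to attack the oxirane. The Payne rearrangement is degenerate here; phenoxide attack at the ring CH2 would give a dihydrobenzofuran. The fallback sets out from 13 and returns at 16, and separates deprotection from acylation. TBAF buffered with acetic acid (1:1, THF, 0 °C → rt) should remove both silyl groups without generating a naked alkoxide, giving (S)-5-(dimethoxymethyl)-2-[2-(hydroxymethyl)oxiran-2-yl]phenol F4, which is isolated. Acylation of both hydroxyls with 14 (Et3N, DMAP cat., CH2Cl2, 0 °C) then gives 16.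

Step 8. The risk is acid-induced opening or Meinwald rearrangement of the tertiary benzylic oxirane, possibly assisted by a neighbouring ester carbonyl, competing with acetal hydrolysis. The fallback sets out from 5 and returns at 17, and carries the formyl carbon as a vinyl group that is unmasked without acid.
- Wittig methylenation of 5 (Ph3PCH3Br, KN(SiMe3)2, THF) should give 1-bromo-2-(triisopropylsilyloxy)-4-vinylbenzene F5.
- Magnesium insertion and acylation with 3, as in step 5, should give 2-(tert-butyldimethylsilyloxy)-1-[2-(triisopropylsilyloxy)-4-vinylphenyl]ethan-1-one F6.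
- The catalytic asymmetric methylene transfer of step 6, to which a styrene is inert, should give (R)-2-[(tert-butyldimethylsilyloxy)methyl]-2-[2-(triisopropylsilyloxy)-4-vinylphenyl]oxirane F7.
- The exchange of step 7 should give [(R)-2-[2-(3-methylbutanoyloxy)-4-vinylphenyl]oxiran-2-yl]methyl 3-methylbutanoate F8.
- Ozonolysis with reductive work-up (O3, CH2Cl2, −78 °C; PPh3) should cleave the vinyl group under neutral conditions and give 17.

**Further compounds**
F1 | step 6 | tert-butyl({2-[4-(dimethoxymethyl)-2-(triisopropylsilyloxy)phenyl]prop-2-en-1-yl}oxy)dimethylsilane | CC(C)(C)[Si](C)(C)OCC(=C)c1ccc(C(OC)OC)cc1O[Si](C(C)C)(C(C)C)C(C)C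
F2 | step 6 | 2-[4-(dimethoxymethyl)-2-(triisopropylsilyloxy)phenyl]prop-2-en-1-ol | OCC(=C)c1ccc(C(OC)OC)cc1O[Si](C(C)C)(C(C)C)C(C)C
F3 | step 6 | [(S)-2-[4-(dimethoxymethyl)-2-(triisopropylsilyloxy)phenyl]oxiran-2-yl]methanol | OC[C@@]1(c2ccc(C(OC)OC)cc2O[Si](C(C)C)(C(C)C)C(C)C)CO1
F4 | step 7 | (S)-5-(dimethoxymethyl)-2-[2-(hydroxymethyl)oxiran-2-yl]phenol | OC[C@@]1(c2ccc(C(OC)OC)cc2O)CO1
F5 | step 8 | 1-bromo-2-(triisopropylsilyloxy)-4-vinylbenzene | C=Cc1ccc(Br)c(O[Si](C(C)C)(C(C)C)C(C)C)c1
F6 | step 8 | 2-(tert-butyldimethylsilyloxy)-1-[2-(triisopropylsilyloxy)-4-vinylphenyl]ethan-1-one | CC(C)(C)[Si](C)(C)OCC(=O)c1ccc(C=C)cc1O[Si](C(C)C)(C(C)C)C(C)C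
F7 | step 8 | (R)-2-[(tert-butyldimethylsilyloxy)methyl]-2-[2-(triisopropylsilyloxy)-4-vinylphenyl]oxirane | CC(C)(C)[Si](C)(C)OC[C@@]1(c2ccc(C=C)cc2O[Si](C(C)C)(C(C)C)C(C)C)CO1
F8 | step 8 | [(R)-2-[2-(3-methylbutanoyloxy)-4-vinylphenyl]oxiran-2-yl]methyl 3-methylbutanoate | CC(C)CC(=O)OC[C@@]1(c2ccc(C=C)cc2OC(=O)CC(C)C)CO1
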